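The catalyst in a closed flask is a fixed sum, 15 mM here, shared between working and dead forms, and that sum moves when somebody adds to it.

| setting | delta | flask |
|---|---|---|
| starting material | 1.5 M | 1.5 M |
| second substrate | 0.75 M | 0.750 M |
| reagent | 2.25 M | 2.25 M |
| capture agent | 0.15 M | 0.150 M |
| free catalyst | 15 mM | 15 mM |
| remark | the very flask that is asked about, followed so far |  |
| time |  | 8.0 h |

delta run (percent of the starting material charged)

| time / min | target / % | starting material / % |
|---|---|---|
| 25.0 | 23.1 | 73.5 |
| 80.0 | 34.6 | 61.2 |
| 150 | 32.8 | 58.9 |
| 180 | 34.1 | 59.5 |
| 300 | 32.9 | 58.5 |
| 360 | 35.4 | 56.8 |
| 480 | 33.6 | 58.7 |

(scatter of a reading: 1 percentage point)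

- west: at 8.0 h take out 90% of the target then present, then wait 15 h
- north-east: change nothing and wait 15 h more
- south-east: at 8.0 h add free catalyst, 50.0% of the amount charged, then wait 15 h

- what is taken out of target is counted as made
- the numbers in the tables scatter by 1 percentage point (one standard deviation)
- additions bring no volume worth counting

* target, in percent of the starting material first charged, at 8.0 h
* what to do for the largest gain in target; "none" if nothing gains more than 2 percentage points (west / north-east / south-east / none)
* target present, with what was taken out counted in, in percent of the starting material first charged, after west
* target present, with what was taken out counted in, in percent of the starting material first charged, after south-east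

Examiner: What do the readings of this flask show?

Answer: From 150 min on, target is flat within the scatter, with a mean of 33.8%. That is my answer for now.

Examiner: Has the starting material run out?

Answer: No, its mean there is 58.5%.

Examiner: Then it may be an equilibrium. Why not?

Answer: The readings can't exclude it outright, and that is the weak spot. I commit to a dead catalyst, and so waiting and taking out target each leave the count at 33.8%.

Examiner: What do you carry away from this?

Answer: The net turnover number, target standing in this flask per catalyst charged once the catalyst has stopped, 33.8. It counts target present, not target made, and it belongs to this flask with these charges.

Examiner: So does half a dose buy half of that?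

Answer: By plain proportion to the net turnover number it buys 17 percentage points, for a sum of 50.6%. But the readings of this flask put 41.5% of its starting material as already used, so I hold that sum as a proportion, not as my expectation here.

The forecast gives 33.9% now and 34% after west. It chooses south-east, with 39%, less than my proportional sum. In its own words, “the catalyst has most likely died, rather than the reaction reaching equilibrium”.

The flask gives 34.0%, 34.0% after west, and 40.5% after south-east. At 480 min, trapped intermediate holds >99.9% of the catalyst and free catalyst 0%, so the dead catalyst was the step that carried the forecast. The gain of 6.5 points stands above the margin of 2 points. Per catalyst added, that is 13.0 target, fewer than the 33.8 of the first charge.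

    starting material + free catalyst ⇌ catalyst intermediate A (K = 1.80 L mol⁻¹, k = 0.0780 L mol⁻¹ s⁻¹)
    reagent + catalyst intermediate A → free catalyst + target (k = 0.0520 L mol⁻¹ s⁻¹)
    second substrate + free catalyst ⇌ catalyst intermediate B (K = 220 L mol⁻¹, k = 0.100 L mol⁻¹ s⁻¹)
    reagent + catalyst intermediate B → free catalyst + second product (k = 0.0330 L mol⁻¹ s⁻¹)
    free catalyst + target → free catalyst + over-reaction product (k = 0.0290 L mol⁻¹ s⁻¹)
    catalyst intermediate A + capture agent → trapped intermediate (k = 0.0150 L mol⁻¹ s⁻¹)

In a neighbour flask, the same but with [capture agent] at 0.38 M, my net turnover number, scaled inversely with capture agent, becomes 13.3, which gives 13.3% target. The computed neighbour flask holds 17.4% target.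

The data are calculated with made-up constants, and the scatter is random.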